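**Retrosynthetic overview**
1. Ring C (the seven-membered lactone–ether ring) is opened last: first the lactone C(=O)–O bond (lactonisation of a hydroxy acid), then the diaryl ether O–C bond (SNAr of a chromanone 6-OH on a ring-A fluoride flanked by CHO and CO2Me, both of which the target keeps).
2. Ring D (the pyranone) and the complete substitution pattern of ring B are traced to 2-methoxy-6-methyl-1,4-benzoquinone and 3-methylbut-2-enal: the ketone carbon C-4 is joined to C-4a and the ring oxygen O-1 to the gem-dimethyl carbon C-2 in one photoacylation/oxa-Michael operation.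
3. Enabling feature: in ring B the pyran oxygen O-1 (on C-8a) and the diaryl-ether oxygen (on C-6) are para to each other, so ring B is a masked para-quinone. Its C–H next to the O-1 carbonyl (the future C-4a) accepts an acyl radical, and C-2 is the β-carbon of a 3-methylbut-2-enoyl unit that the liberated C-8a hydroxyl reaches in a six-membered closure.
4. Ring A is bought as 3-fluoro-5-methylanisole and dressed by para-bromination, lithiation/formylation between F and OMe, and carbonylation.
5. Order of ring formation: ring B (bought, oxidised to the quinone) → ring D (key step) → ring A joined through the ether → ring C by lactonisation.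

Key step: step 2

Remark: the target has no stereocentre (C-2 of the pyranone carries two methyl groups), so the route has no stereochemical task; compounds 1, 3 and 6 are taken as catalogue chemicals.

**Step 1**
Reactants: 1 2-methoxy-6-methylphenol
Product: 2 2-methoxy-6-methyl-1,4-benzoquinone
Conditions: (KO3S)2NO (2.2 equiv), KH2PO4, H2O/acetone, 0 °C → rt
Reagents that add atoms: dipotassium nitrosodisulfonate (Fremy's salt), [K+].[K+].[O]N(S(=O)(=O)[O-])S(=O)(=O)[O-]
Why: Teuber oxidation, in which the phenoxyl radical of 1 is trapped at its free para position by a second nitroxyl and collapses to the quinone; both ortho positions are substituted, so only the para-quinone should form.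

**Step 2**
Reactants: 2 2-methoxy-6-methyl-1,4-benzoquinone; 3 3-methylbut-2-enal
Product: 5 6-hydroxy-7-methoxy-2,2,5-trimethylchroman-4-one, via acylhydroquinone 4 (not isolated)
Conditions: hν (blue LEDs, 450 nm), 3 (5 equiv), benzene, Ar, rt; then DBU (0.3 equiv), dark, rt; AcOH
Reagents that add atoms: none
Why: Visible light is absorbed only by quinone 2, whose triplet abstracts the formyl hydrogen of 3; the 3-methylbut-2-enoyl radical then bonds to C-5 of the quinone (in the radical pair or by addition to ground-state 2), and tautomerisation gives acylhydroquinone 4. DBU then ionises the hydroxyl ortho to the acyl group, and the phenoxide adds to the β,β-dimethyl enone to close the pyranone ring (6-endo-trig oxa-Michael). The closest known reaction types are the photo-Friedel–Crafts acylation of 1,4-quinones with aldehydes, including α,β-unsaturated ones, and the base-mediated cyclisation of 2-hydroxyaryl 3-methylbut-2-enyl ketones to 2,2-dimethylchroman-4-ones. No stereocentre arises, because the new quaternary carbon carries two methyl groups. The step needs C-5 over C-3 acylation, C- over O-acylation and closure by the correct hydroxyl: the methoxy group makes C-2=C-3 an electron-rich vinylogous ester that the nucleophilic acyl radical should avoid, the methyl group blocks C-6, and only the hydroxyl derived from the C-4 carbonyl is ortho to the acyl group. The conjugated acyl radical is not expected to lose CO, and the enal should not absorb at 450 nm.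

**Step 3**
Reactants: 6 1-fluoro-3-methoxy-5-methylbenzene
Product: 7 2-bromo-1-fluoro-5-methoxy-3-methylbenzene
Conditions: NBS (1.05 equiv), MeCN, 0 °C → rt
Reagents that add atoms: N-bromosuccinimide, O=C1CCC(=O)N1Br
Why: Electrophilic aromatic bromination, which for anisoles with NBS in acetonitrile should occur para to the methoxy group, the strongest donor, here the position between F and CH3.

**Step 4**
Reactants: 7 2-bromo-1-fluoro-5-methoxy-3-methylbenzene
Product: 10 3-bromo-2-fluoro-6-methoxy-4-methylbenzaldehyde, via aryllithium 8 (not isolated), via lithium hemiaminal alkoxide 9 (not isolated)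
Conditions: LiN(iPr)2 (1.1 equiv), THF, −78 °C; DMF, −78 → 0 °C; aq. HCl
Reagents that add atoms: N,N-dimethylformamide, CN(C)C=O
Why: Directed ortho-metalation, in which the amide base removes the only hydrogen flanked by fluorine and methoxy without touching the C–Br bond; aryllithium 8 adds to DMF to give the tetrahedral adduct 9 (a transient racemic centre), which releases the aldehyde on acidic work-up.

**Step 5**
Reactants: 10 3-bromo-2-fluoro-6-methoxy-4-methylbenzaldehyde
Product: 11 methyl 2-fluoro-3-formyl-4-methoxy-6-methylbenzoate
Conditions: CO (1 atm), MeOH (10 equiv), Pd(OAc)2 (3 mol%), Xantphos (6 mol%), Et3N, toluene, 80 °C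
Reagents that add atoms: carbon monoxide, [C-]#[O+]; methanol, CO
Why: Palladium-catalysed alkoxycarbonylation, in which zerovalent palladium inserts into the C–Br bond, CO inserts and methanol cleaves the acylpalladium; the wide-bite-angle ligand permits atmospheric CO, and the aldehyde and aryl fluoride should be inert.

**Step 6**
Reactants: 5 6-hydroxy-7-methoxy-2,2,5-trimethylchroman-4-one; 11 methyl 2-fluoro-3-formyl-4-methoxy-6-methylbenzoate
Product: 12 methyl 3-formyl-4-methoxy-6-methyl-2-[(7-methoxy-2,2,5-trimethyl-4-oxochroman-6-yl)oxy]benzoate
Conditions: Cs2CO3 (1.5 equiv), DMSO, Ar, 60 °C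
Reagents that add atoms: none
Why: Nucleophilic aromatic substitution (SNAr), in which the fluoride of 11 is activated by the ortho formyl and ortho ester groups that stabilise the Meisenheimer adduct while the donors sit meta to the reacting carbon; the 6-OH is the only free hydroxyl of 5, so the ether oxygen is placed unambiguously.

**Step 7**
Reactants: 12 methyl 3-formyl-4-methoxy-6-methyl-2-[(7-methoxy-2,2,5-trimethyl-4-oxochroman-6-yl)oxy]benzoate
Product: 13 3-formyl-4-hydroxy-6-methyl-2-[(7-hydroxy-2,2,5-trimethyl-4-oxochroman-6-yl)oxy]benzoic acid
Conditions: BBr3 (6 equiv), CH2Cl2, −78 °C → rt; H2O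
Reagents that add atoms: none
Why: Lewis-acid dealkylation with BBr3, in which bromide attacks the methyl carbons of the boron-complexed ethers and ester (alkyl–oxygen cleavage, unaffected by the shielding of the ester carbonyl); the diaryl ether and the vinylogous-ester oxygen of the pyranone are less basic and should survive, and the formyl group is returned on hydrolysis.

**Step 8**
Reactants: 13 3-formyl-4-hydroxy-6-methyl-2-[(7-hydroxy-2,2,5-trimethyl-4-oxochroman-6-yl)oxy]benzoic acid
Product: 15 mollicellin A, via mixed anhydride 14 (not isolated)
Conditions: (CF3CO)2O (3 equiv), CH2Cl2, 0 °C → rt; aq. NaHCO3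
Reagents that add atoms: none
Why: Mixed-anhydride lactonisation, in which the acid is activated as 14 and attacked by the phenol held next to it by the diaryl ether (seven-membered ring); the other phenol is hydrogen-bonded to the formyl group and para to the acyl carbon, and any aryl trifluoroacetate should be cleaved in the bicarbonate wash.

**Compound list**
1 | 2-methoxy-6-methylphenol | COc1cccc(C)c1O | starting material
2 | 2-methoxy-6-methyl-1,4-benzoquinone | COC1=CC(=O)C=C(C)C1=O | intermediate
3 | 3-methylbut-2-enal | CC(C)=CC=O | starting material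
4 | 1-(3,6-dihydroxy-4-methoxy-2-methylphenyl)-3-methylbut-2-en-1-one | COc1cc(O)c(C(=O)C=C(C)C)c(C)c1O | intermediate (not isolated)
5 | 6-hydroxy-7-methoxy-2,2,5-trimethylchroman-4-one | COc1cc2OC(C)(C)CC(=O)c2c(C)c1O | intermediate
6 | 1-fluoro-3-methoxy-5-methylbenzene (3-fluoro-5-methylanisole) | COc1cc(C)cc(F)c1 | starting material
7 | 2-bromo-1-fluoro-5-methoxy-3-methylbenzene | COc1cc(C)c(Br)c(F)c1 | intermediate
8 | (3-bromo-2-fluoro-6-methoxy-4-methylphenyl)lithium | [Li]c1c(F)c(Br)c(C)cc1OC | intermediate (not isolated)
9 | lithium (3-bromo-2-fluoro-6-methoxy-4-methylphenyl)(dimethylamino)methanolate, racemic | [Li+].[O-]C(N(C)C)c1c(F)c(Br)c(C)cc1OC | intermediate (not isolated)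
10 | 3-bromo-2-fluoro-6-methoxy-4-methylbenzaldehyde | COc1cc(C)c(Br)c(F)c1C=O | intermediate
11 | methyl 2-fluoro-3-formyl-4-methoxy-6-methylbenzoate | COC(=O)c1c(C)cc(OC)c(C=O)c1F | intermediate
12 | methyl 3-formyl-4-methoxy-6-methyl-2-[(7-methoxy-2,2,5-trimethyl-4-oxochroman-6-yl)oxy]benzoate | COC(=O)c1c(C)cc(OC)c(C=O)c1Oc1c(OC)cc2OC(C)(C)CC(=O)c2c1C | intermediate
13 | 3-formyl-4-hydroxy-6-methyl-2-[(7-hydroxy-2,2,5-trimethyl-4-oxochroman-6-yl)oxy]benzoic acid | OC(=O)c1c(C)cc(O)c(C=O)c1Oc1c(O)cc2OC(C)(C)CC(=O)c2c1C | intermediate
14 | mixed anhydride of acid 13 with trifluoroacetic acid | O=C(OC(=O)C(F)(F)F)c1c(C)cc(O)c(C=O)c1Oc1c(O)cc2OC(C)(C)CC(=O)c2c1C | intermediate (not isolated)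
15 | mollicellin A | Cc1cc(O)c(C=O)c2c1C(=O)Oc1cc3c(c(C)c1O2)C(=O)CC(C)(C)O3 | target

**Step count**
Total: 8 steps. Longest linear sequence: 6 steps (steps 3, 4, 5, 6, 7, 8, from 6 to 15).

**Steps most likely to fail**

Step 2. The excited quinone may abstract hydrogen from its own methoxy group, add to the enal double bond, or the radical pair may combine at oxygen instead of carbon, so that little C-5 acylation takes place. The fallback sets out from quinone 2 and uses acid chemistry. Reduction with Na2S2O4 (EtOAc/H2O) would give 2-methoxy-6-methylbenzene-1,4-diol F1. Heating F1 with 3-methylbut-2-enoic acid in P2O5/MeSO3H at 70 °C should acylate the position para to the methoxy group and ortho to the 4-OH (Friedel–Crafts acylation) and close the pyranone by oxa-Michael addition in the same medium. The fallback returns to the route at compound 5.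

Step 6. The doubly ortho-substituted phenoxide may add too slowly to a fluoride carbon shielded on both faces by the twisted ester, so that base-induced condensation between the formyl group and the chromanone methylene takes over. The fallback sets out from 5 and 10 and forms the ether before the ester exists. SNAr of 5 on the fluoride of 10 (K2CO3, DMF, 100 °C), which has only in-plane neighbours (CHO and Br), should give 3-bromo-6-methoxy-4-methyl-2-[(7-methoxy-2,2,5-trimethyl-4-oxochroman-6-yl)oxy]benzaldehyde F2. Alkoxycarbonylation of F2 under the conditions of step 5 (CO, MeOH, Pd(OAc)2, Xantphos, Et3N) would then install the ester. The fallback returns to the route at compound 12.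

Step 7. Dealkylation of the shielded methyl ester may stop short, or the strong Lewis acid may attack the formyl group or open the pyranone at this late, polyfunctional stage. The fallback sets out from 5 and 10 and exchanges the protecting groups so that a milder Lewis acid suffices.
- BBr3 on the simple chromanone 5 (CH2Cl2, −78 → 0 °C) would give 6,7-dihydroxy-2,2,5-trimethylchroman-4-one F3.
- Benzyl bromide (1.0 equiv) with K2CO3 in DMF should alkylate the more acidic, unhindered 7-OH (para to the ketone) to give 7-(benzyloxy)-6-hydroxy-2,2,5-trimethylchroman-4-one F4.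
- Carbonylation of 10 as in step 5, with benzyl alcohol in place of methanol, would give benzyl 2-fluoro-3-formyl-4-methoxy-6-methylbenzoate F5.
- SNAr of F4 on F5 (Cs2CO3, DMSO, 60 °C) should give benzyl 2-{[7-(benzyloxy)-2,2,5-trimethyl-4-oxochroman-6-yl]oxy}-3-formyl-4-methoxy-6-methylbenzoate F6.
- BCl3 (CH2Cl2, −78 → 0 °C) should remove both benzyl groups and the methyl ether chelated by the formyl group.

The fallback returns to the route at compound 13.

**Further compounds**
F1 | step 2 | 2-methoxy-6-methylbenzene-1,4-diol | COc1cc(O)cc(C)c1O
F2 | step 6 | 3-bromo-6-methoxy-4-methyl-2-[(7-methoxy-2,2,5-trimethyl-4-oxochroman-6-yl)oxy]benzaldehyde | COc1cc(C)c(Br)c(Oc2c(OC)cc3OC(C)(C)CC(=O)c3c2C)c1C=O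
F3 | step 7 | 6,7-dihydroxy-2,2,5-trimethylchroman-4-one | Oc1cc2OC(C)(C)CC(=O)c2c(C)c1O
F4 | step 7 | 7-(benzyloxy)-6-hydroxy-2,2,5-trimethylchroman-4-one | Oc1c(OCc2ccccc2)cc2OC(C)(C)CC(=O)c2c1C
F5 | step 7 | benzyl 2-fluoro-3-formyl-4-methoxy-6-methylbenzoate | O=C(OCc1ccccc1)c1c(C)cc(OC)c(C=O)c1F
F6 | step 7 | benzyl 2-{[7-(benzyloxy)-2,2,5-trimethyl-4-oxochroman-6-yl]oxy}-3-formyl-4-methoxy-6-methylbenzoate | O=C(OCc1ccccc1)c1c(C)cc(OC)c(C=O)c1Oc1c(OCc2ccccc2)cc2OC(C)(C)CC(=O)c2c1C
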